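**Plan**

- Retrosynthetic cuts: (a) O1–C2 of the dihydropyran ring (retro-hydroalkoxylation), giving the achiral open-chain quinol acid 12; (b) the carboxyl carbon, traced back to the terminal (E)-methyl of a farnesyl chain; (c) the aryl–CH2 bond (C4a–C4), giving aryl bromide 3 and (2E,6E)-farnesyl bromide 4.
- Forward order: the arene and the intact C15 chain are joined (step 3), the chain end is oxidised to the (E)-enoic acid (steps 4–5), the quinol is unmasked through the quinone (steps 6–7), and the only ring that is built, the dihydropyran, closes last (step 8).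
- Stereochemistry: the 6E bond and the E bond that later cyclises come with 4; 2E comes from the E-selective allylic oxidation. The single stereocentre C2 is set in step 8 by a confined chiral Brønsted acid that imitates tocopherol cyclase (biomimetic quinol to chromanol cyclisation).
- Enabling feature: ring atoms C4–C3–C2 and the 2-CH3 are one prenyl unit, so O1–C2 is the Markovnikov O–H adduct across C10=C11 of 12 (acid numbering, C1 = CO2H, C12 = benzylic CH2). O1 is the only quinol oxygen ortho to the chain (the oxygen at C6 is para), and the chain's C2=C3 bond is deactivated by conjugation with CO2H.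

Key step: step 8

Assumption: (2E,6E)-farnesyl bromide 4 is bought as the pure E,E isomer; the sense of induction of the chiral acid cannot be predicted, so both catalyst antipodes would be screened and the (R)-selective one used.

**Route**

Step 1
Reactants: 1 4-methoxy-2-methylphenol
Product: 2 2-bromo-4-methoxy-6-methylphenol
Conditions: NBS (1.0 equiv), i-Pr2NH (10 mol %), CH2Cl2, 0 °C
Reagents that add atoms: N-bromosuccinimide, O=C1CCC(=O)N1Br
Why: Amine-mediated electrophilic bromination of a phenol goes ortho to the free OH, and C6 is the only open ortho position (para is blocked by OCH3).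

Step 2
Reactants: 2 2-bromo-4-methoxy-6-methylphenol
Product: 3 1-bromo-2,5-dimethoxy-3-methylbenzene
Conditions: MeI, K2CO3, acetone, reflux
Reagents that add atoms: iodomethane, CI
Why: Williamson O-methylation gives the quinol dimethyl ether, which survives the organometallic and oxidation steps and can later be unmasked oxidatively without acid.

Step 3
Reactants: 3 1-bromo-2,5-dimethoxy-3-methylbenzene; 4 (2E,6E)-farnesyl bromide
Product: 7 1-[(2E,6E)-3,7,11-trimethyldodeca-2,6,10-trien-1-yl]-2,5-dimethoxy-3-methylbenzene, via 2,5-dimethoxy-3-methylphenyllithium 5 (not isolated), via (2,5-dimethoxy-3-methylphenyl)copper 6 (not isolated)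
Conditions: n-BuLi, THF, −78 °C; CuBr·SMe2, −78 → −40 °C; then 4, −78 → 0 °C
Reagents that add atoms: none
Why: Bromine–lithium exchange, transmetalation to the arylcopper and SN2 allylation of the primary allylic bromide is the standard polyprenyl–arene coupling and should keep the 2E,6E geometry of the chain.

Step 4
Reactants: 7 1-[(2E,6E)-3,7,11-trimethyldodeca-2,6,10-trien-1-yl]-2,5-dimethoxy-3-methylbenzene
Product: 8 (2E,6E,10E)-12-(2,5-dimethoxy-3-methylphenyl)-2,6,10-trimethyldodeca-2,6,10-trien-1-ol
Conditions: SeO2 (cat.), t-BuOOH, salicylic acid (cat.), CH2Cl2, 0 °C → rt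
Reagents that add atoms: selenium dioxide, O=[Se]=O (transfers the oxygen); tert-butyl hydroperoxide, CC(C)(C)OO (terminal oxygen source)
Why: Catalytic SeO2 allylic oxidation (ene reaction, then [2,3]-shift; Riley type) prefers the least hindered terminal isopropylidene unit and its (E)-methyl group, so the new allylic alcohol should be 2E; any enal formed alongside converges in step 5.

Step 5
Reactants: 8 (2E,6E,10E)-12-(2,5-dimethoxy-3-methylphenyl)-2,6,10-trimethyldodeca-2,6,10-trien-1-ol
Product: 10 (2E,6E,10E)-12-(2,5-dimethoxy-3-methylphenyl)-2,6,10-trimethyldodeca-2,6,10-trienoic acid, via (2E,6E,10E)-enal 9 (not isolated)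
Conditions: MnO2, CH2Cl2, rt, filter; then NaClO2, NaH2PO4, 2-methylbut-2-ene, t-BuOH/H2O, 0 °C → rt
Reagents that add atoms: sodium chlorite, [Na+].[O-]Cl=O
Why: MnO2 oxidises only the allylic alcohol, and the Lindgren–Pinnick oxidation should take the enal to the acid without touching the trisubstituted alkenes or isomerising the 2E bond.

Step 6
Reactants: 10 (2E,6E,10E)-12-(2,5-dimethoxy-3-methylphenyl)-2,6,10-trimethyldodeca-2,6,10-trienoic acid
Product: 11 (2E,6E,10E)-2,6,10-trimethyl-12-(5-methyl-3,6-dioxocyclohexa-1,4-dien-1-yl)dodeca-2,6,10-trienoic acid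
Conditions: (NH4)2Ce(NO3)6, MeCN/H2O, 0 °C
Reagents that add atoms: water, O (source of the quinone oxygens; the OCH3 groups leave as methanol)
Why: Oxidative demethylation of a 1,4-dimethoxyarene to the p-benzoquinone is the usual unmasking for polyprenylquinones, tolerates isolated trisubstituted alkenes and the acid, and avoids acid conditions that could close the ring racemically.

Step 7
Reactants: 11 (2E,6E,10E)-2,6,10-trimethyl-12-(5-methyl-3,6-dioxocyclohexa-1,4-dien-1-yl)dodeca-2,6,10-trienoic acid
Product: 12 (2E,6E,10E)-12-(2,5-dihydroxy-3-methylphenyl)-2,6,10-trimethyldodeca-2,6,10-trienoic acid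
Conditions: Na2S2O4, EtOAc/H2O, rt, Ar; dried and used at once
Reagents that add atoms: none
Why: Neutral biphasic dithionite reduction of a quinone to the quinol, which is air-sensitive and is therefore carried directly into step 8.

Step 8
Reactants: 12 (2E,6E,10E)-12-(2,5-dihydroxy-3-methylphenyl)-2,6,10-trimethyldodeca-2,6,10-trienoic acid
Product: 13 (2E,6E)-9-[(2R)-6-hydroxy-2,8-dimethyl-3,4-dihydro-2H-chromen-2-yl]-2,6-dimethylnona-2,6-dienoic acid
Conditions: confined chiral imidodiphosphorimidate Brønsted acid (IDPi; BINOL backbone with 3,3′-aryl walls, N-triflyl core; 5 mol %), CHCl3, 5 Å MS, −20 °C → rt, Ar, dark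
Reagents that add atoms: none
Why: Proposed new method: the acid, hydrogen-bonded to O1–H of 12, should transfer its proton to C11 (the CH end of C10=C11) while O1 bonds to C10 in a concerted, asynchronous anti addition, so that no free tertiary cation is needed; the closest known reaction types are the IDPi-catalysed intramolecular hydroalkoxylation of unactivated alkenols, the racemic acid-catalysed chromanol cyclisation of prenylquinols and the tocopherol-cyclase reaction. The dihydropyran ring closes 6-endo-trig in the Markovnikov sense (O1–C2 bond). C2 is the only new stereocentre and is controlled by the catalyst pocket, which must tell the CH3 flank from the CH2 flank of the fixed (E)-alkene so that O1 adds to one face. Site selectivity among three trisubstituted alkenes is needed: C2=C3 is deactivated by conjugation with CO2H, C6=C7 has no hydroxyl within reach for concerted delivery, and only O1 (not the para O–H) can reach C10. The main risks are stepwise protonation at C6=C7 followed by carbocyclisation and a racemic background reaction, which low temperature and the non-polar medium are meant to suppress.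

**Compound list**

1 | 4-methoxy-2-methylphenol | COc1ccc(O)c(C)c1 | starting material
2 | 2-bromo-4-methoxy-6-methylphenol | COc1cc(C)c(O)c(Br)c1 | intermediate
3 | 1-bromo-2,5-dimethoxy-3-methylbenzene | COc1cc(C)c(OC)c(Br)c1 | intermediate
4 | (2E,6E)-farnesyl bromide, (2E,6E)-1-bromo-3,7,11-trimethyldodeca-2,6,10-triene | CC(C)=CCC/C(C)=C/CC/C(C)=C/CBr | starting material
5 | 2,5-dimethoxy-3-methylphenyllithium | COc1cc(C)c(OC)c([Li])c1 | intermediate
6 | (2,5-dimethoxy-3-methylphenyl)copper | COc1cc(C)c(OC)c([Cu])c1 | intermediate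
7 | 1-[(2E,6E)-3,7,11-trimethyldodeca-2,6,10-trien-1-yl]-2,5-dimethoxy-3-methylbenzene | COc1cc(C)c(OC)c(C/C=C(\C)CC/C=C(\C)CCC=C(C)C)c1 | intermediate
8 | (2E,6E,10E)-12-(2,5-dimethoxy-3-methylphenyl)-2,6,10-trimethyldodeca-2,6,10-trien-1-ol | COc1cc(C)c(OC)c(C/C=C(\C)CC/C=C(\C)CC/C=C(\C)CO)c1 | intermediate
9 | (2E,6E,10E)-12-(2,5-dimethoxy-3-methylphenyl)-2,6,10-trimethyldodeca-2,6,10-trienal | COc1cc(C)c(OC)c(C/C=C(\C)CC/C=C(\C)CC/C=C(\C)C=O)c1 | intermediate
10 | (2E,6E,10E)-12-(2,5-dimethoxy-3-methylphenyl)-2,6,10-trimethyldodeca-2,6,10-trienoic acid | COc1cc(C)c(OC)c(C/C=C(\C)CC/C=C(\C)CC/C=C(\C)C(=O)O)c1 | intermediate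
11 | (2E,6E,10E)-2,6,10-trimethyl-12-(5-methyl-3,6-dioxocyclohexa-1,4-dien-1-yl)dodeca-2,6,10-trienoic acid | CC1=CC(=O)C=C(C/C=C(\C)CC/C=C(\C)CC/C=C(\C)C(=O)O)C1=O | intermediate
12 | (2E,6E,10E)-12-(2,5-dihydroxy-3-methylphenyl)-2,6,10-trimethyldodeca-2,6,10-trienoic acid | Cc1cc(O)cc(C/C=C(\C)CC/C=C(\C)CC/C=C(\C)C(=O)O)c1O | intermediate
13 | (2E,6E)-9-[(2R)-6-hydroxy-2,8-dimethyl-3,4-dihydro-2H-chromen-2-yl]-2,6-dimethylnona-2,6-dienoic acid | C/C(=C\CC[C@]1(C)CCc2cc(O)cc(C)c2O1)CC/C=C(\C)C(=O)O | target

**Step count and risks**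

Total steps: 8. Longest linear sequence: 8 steps (1 → 13).

Steps most likely to fail:

1. Step 8 (Proposed new method). What may go wrong: insufficient facial discrimination at the trisubstituted alkene, or stepwise protonation at the central alkene leading to carbocyclisation. The fallback uses known chemistry, sets out from 2 and comes back at 13 (it replaces steps 2–8). The stereocentre is set by a palladium-catalysed asymmetric allylic etherification and the chain is attached afterwards by B-alkyl Suzuki coupling.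
   - Heck arylation of but-3-en-2-ol with 2 [Pd(OAc)2, Bu4NCl, NaHCO3, DMF, 80 °C] gives 4-(2-hydroxy-5-methoxy-3-methylphenyl)butan-2-one F1.
   - Horner–Wadsworth–Emmons olefination (triethyl phosphonoacetate, NaH, THF; E isomer separated) gives ethyl (2E)-5-(2-hydroxy-5-methoxy-3-methylphenyl)-3-methylpent-2-enoate F2.
   - DIBAL-H reduction gives 2-[(3E)-5-hydroxy-3-methylpent-3-en-1-yl]-4-methoxy-6-methylphenol F3.
   - Its primary hydroxyl is converted (ClCO2Me, pyridine, −20 °C; the flanked phenol stays free) into (2E)-5-(2-hydroxy-5-methoxy-3-methylphenyl)-3-methylpent-2-en-1-yl methyl carbonate F4.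
   - Intramolecular asymmetric allylic alkylation [Pd2(dba)3·CHCl3, DACH-phenyl bisphosphine ligand of the antipode selected for this product, AcOH, CH2Cl2] closes the ring to (2S)-6-methoxy-2,8-dimethyl-2-vinylchroman F5. This has the same spatial arrangement as 2R in 13; the descriptor changes because vinyl outranks C3.
   - In parallel, pent-4-yn-1-ol is taken by Negishi carboalumination/iodination (AlMe3, Cp2ZrCl2; I2) to (4E)-5-iodo-4-methylpent-4-en-1-ol F6, oxidised (Dess–Martin periodinane) to (4E)-5-iodo-4-methylpent-4-enal F7, and olefinated with methyl 2-(triphenylphosphoranylidene)propanoate to methyl (2E,6E)-7-iodo-2,6-dimethylhepta-2,6-dienoate F8.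
   - Hydroboration of F5 with 9-BBN gives 9-{2-[(2R)-6-methoxy-2,8-dimethylchroman-2-yl]ethyl}-9-borabicyclo[3.3.1]nonane F9, which is coupled in the same flask with F8 [Pd(dppf)Cl2, AsPh3, Cs2CO3, DMF/H2O] to methyl (2E,6E)-9-[(2R)-6-methoxy-2,8-dimethylchroman-2-yl]-2,6-dimethylnona-2,6-dienoate F10.
   - NaSEt in DMF at 110 °C cleaves both O-methyl groups by SN2 at carbon and should give 13 after acidification.

2. Step 4. What may go wrong: poor site selectivity of the allylic oxidation (attack at internal allylic positions) and over-oxidation. The fallback sets out from 7 and comes back at 10 (it replaces steps 4–5). It rebuilds the chain terminus by cleavage and olefination instead of C–H oxidation.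
   - Terminal-selective bromohydrin formation (NBS, THF/H2O, 0 °C) gives racemic (6E,10E)-3-bromo-12-(2,5-dimethoxy-3-methylphenyl)-2,6,10-trimethyldodeca-6,10-dien-2-ol F11.
   - K2CO3 in MeOH closes it to racemic 2-[(3E,7E)-9-(2,5-dimethoxy-3-methylphenyl)-3,7-dimethylnona-3,7-dien-1-yl]-3,3-dimethyloxirane F12.
   - Periodic acid (THF/Et2O/H2O) cleaves the epoxide to (4E,8E)-10-(2,5-dimethoxy-3-methylphenyl)-4,8-dimethyldeca-4,8-dienal F13.
   - E-selective Wittig olefination with ethyl 2-(triphenylphosphoranylidene)propanoate gives ethyl (2E,6E,10E)-12-(2,5-dimethoxy-3-methylphenyl)-2,6,10-trimethyldodeca-2,6,10-trienoate F14.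
   - LiOH (THF/MeOH/H2O) then gives 10.

3. Step 3. What may go wrong: incomplete halogen–metal exchange, SN2′ attack, or loss of the 2E geometry through allylic transposition. The fallback sets out from 1 (with 4) and comes back at 7 (it replaces steps 1–3). It uses phenoxide ortho-C-alkylation instead of an aryl-metal coupling.
   - The sodium salt of 1 (NaH, toluene, 0 °C → rt) is alkylated by 4 at its only free ortho carbon to give 4-methoxy-2-methyl-6-[(2E,6E)-3,7,11-trimethyldodeca-2,6,10-trien-1-yl]phenol F15.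
   - O-Methylation (MeI, K2CO3, acetone) gives 7.

**Further compounds**

F1 | step 8 | 4-(2-hydroxy-5-methoxy-3-methylphenyl)butan-2-one | COc1cc(C)c(O)c(CCC(C)=O)c1
F2 | step 8 | ethyl (2E)-5-(2-hydroxy-5-methoxy-3-methylphenyl)-3-methylpent-2-enoate | CCOC(=O)/C=C(\C)CCc1cc(OC)cc(C)c1O
F3 | step 8 | 2-[(3E)-5-hydroxy-3-methylpent-3-en-1-yl]-4-methoxy-6-methylphenol | OC/C=C(\C)CCc1cc(OC)cc(C)c1O
F4 | step 8 | (2E)-5-(2-hydroxy-5-methoxy-3-methylphenyl)-3-methylpent-2-en-1-yl methyl carbonate | COC(=O)OC/C=C(\C)CCc1cc(OC)cc(C)c1O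
F5 | step 8 | (2S)-6-methoxy-2,8-dimethyl-2-vinylchroman | C=C[C@]1(C)CCc2cc(OC)cc(C)c2O1
F6 | step 8 | (4E)-5-iodo-4-methylpent-4-en-1-ol | OCCC/C(C)=C/I
F7 | step 8 | (4E)-5-iodo-4-methylpent-4-enal | O=CCC/C(C)=C/I
F8 | step 8 | methyl (2E,6E)-7-iodo-2,6-dimethylhepta-2,6-dienoate | COC(=O)/C(C)=C/CC/C(C)=C/I
F9 | step 8 | 9-{2-[(2R)-6-methoxy-2,8-dimethylchroman-2-yl]ethyl}-9-borabicyclo[3.3.1]nonane | B1(CC[C@]2(C)CCc3cc(OC)cc(C)c3O2)C4CCCC1CCC4
F10 | step 8 | methyl (2E,6E)-9-[(2R)-6-methoxy-2,8-dimethylchroman-2-yl]-2,6-dimethylnona-2,6-dienoate | C/C(=C\CC[C@]1(C)CCc2cc(OC)cc(C)c2O1)CC/C=C(\C)C(=O)OC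
F11 | step 4 | (6E,10E)-3-bromo-12-(2,5-dimethoxy-3-methylphenyl)-2,6,10-trimethyldodeca-6,10-dien-2-ol (racemic) | COc1cc(C)c(OC)c(C/C=C(\C)CC/C=C(\C)CCC(Br)C(C)(C)O)c1
F12 | step 4 | 2-[(3E,7E)-9-(2,5-dimethoxy-3-methylphenyl)-3,7-dimethylnona-3,7-dien-1-yl]-3,3-dimethyloxirane (racemic) | COc1cc(C)c(OC)c(C/C=C(\C)CC/C=C(\C)CCC2OC2(C)C)c1
F13 | step 4 | (4E,8E)-10-(2,5-dimethoxy-3-methylphenyl)-4,8-dimethyldeca-4,8-dienal | COc1cc(C)c(OC)c(C/C=C(\C)CC/C=C(\C)CCC=O)c1
F14 | step 4 | ethyl (2E,6E,10E)-12-(2,5-dimethoxy-3-methylphenyl)-2,6,10-trimethyldodeca-2,6,10-trienoate | COc1cc(C)c(OC)c(C/C=C(\C)CC/C=C(\C)CC/C=C(\C)C(=O)OCC)c1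
F15 | step 3 | 4-methoxy-2-methyl-6-[(2E,6E)-3,7,11-trimethyldodeca-2,6,10-trien-1-yl]phenol | COc1cc(C)c(O)c(C/C=C(\C)CC/C=C(\C)CCC=C(C)C)c1
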